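**Retrosynthetic overview**
1. Target 23 → (primary ester C–O bond, then one acid deprotection) butenolide acid 18 + cyclohexane diol ester 21; both halves come from one aldehyde, 14.
2. 18 ← 14 by E1cB loss of the carbonate (−CO2), lactol closure and oxidation; 21 ← 14 by Pinnick oxidation, carbonate hydrolysis and carboxylate alkylation.
3. 14 ← 13 (ring-alkene hydrogenation); 13 ← one pot: Au(I) cyclisation of enynyl Boc carbonate 11 to the (Z)-dienyl cyclic carbonate 12, then iminium-catalysed endo Diels–Alder with dienal 6, which sets all four ring stereocentres.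
4. 6 ← HWE of phosphonate 3 with fumaraldehyde mono-acetal 4; 11 ← Corey–Fuchs homologation of (E)-4-methylpent-2-enal 7.
5. Ring order: dioxolanone + cyclohexene together in step 6; the butenolide ring (that half only) in step 8.

Assumption: the SMILES is read as cyclohexane half (1S,2S,5R,6S), butenolide half (4S,5R), both side-chain alkenes E. Abbreviations: TBS = tert-butyldimethylsilyl, PMB = 4-methoxybenzyl.

**Route**

Step 1
Reactants: 1 tert-butyl 2-(diethoxyphosphoryl)acetate
Product: 2 tert-butyl 2-(diethoxyphosphoryl)-3-hydroxypropanoate (racemic)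
Conditions: (CH2O)n, piperidine (cat.), MeOH, 65 °C
Reagents that add atoms: paraformaldehyde (formaldehyde), C=O
Why: Amine-catalysed aldol-type hydroxymethylation of the doubly activated methylene; with a weak amine base the adduct does not collapse by Horner–Wadsworth–Emmons elimination.

Step 2
Reactants: 2 tert-butyl 2-(diethoxyphosphoryl)-3-hydroxypropanoate
Product: 3 tert-butyl 3-[(tert-butyldimethylsilyl)oxy]-2-(diethoxyphosphoryl)propanoate (racemic)
Conditions: TBSCl, imidazole, CH2Cl2, 0 °C → rt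
Reagents that add atoms: tert-butyldimethylsilyl chloride, CC(C)(C)[Si](C)(C)Cl
Why: Standard silylation of the primary alcohol (Corey TBS protection).

Step 3
Reactants: 3 tert-butyl 3-[(tert-butyldimethylsilyl)oxy]-2-(diethoxyphosphoryl)propanoate; 4 (2E)-4,4-dimethoxybut-2-enal
Product: 6 tert-butyl (2E,4E)-2-{[(tert-butyldimethylsilyl)oxy]methyl}-6-oxohexa-2,4-dienoate, via tert-butyl (2E,4E)-2-{[(tert-butyldimethylsilyl)oxy]methyl}-6,6-dimethoxyhexa-2,4-dienoate 5 (not isolated)
Conditions: NaH, THF, 0 °C → rt; then Amberlyst-15, acetone–H2O, rt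
Reagents that add atoms: water, O
Why: Horner–Wadsworth–Emmons olefination of the unhindered enal with the α-branched phosphonate gives the (E)-trisubstituted enoate (ester trans to the chain; minor Z isomer removed by chromatography), and the vinylogous dimethyl acetal is hydrolysed under acid mild enough to keep the TBS ether.

Step 4
Reactants: 7 (2E)-4-methylpent-2-enal
Product: 8 (3E)-1,1-dibromo-5-methylhexa-1,3-diene
Conditions: CBr4, PPh3, CH2Cl2, 0 °C
Reagents that add atoms: carbon tetrabromide, BrC(Br)(Br)Br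
Why: Corey–Fuchs dibromo-olefination (Wittig-type) of the aldehyde; the E-alkene is untouched.

Step 5
Reactants: 8 (3E)-1,1-dibromo-5-methylhexa-1,3-diene
Product: 11 tert-butyl (4E)-6-methylhept-4-en-2-yn-1-yl carbonate, via lithium (3E)-5-methylhex-3-en-1-yn-1-ide 9 (not isolated), via lithium (4E)-6-methylhept-4-en-2-yn-1-olate 10 (not isolated)
Conditions: n-BuLi (2.1 equiv), THF, −78 → 0 °C; (CH2O)n, 0 °C → rt; Boc2O, 0 °C → rt
Reagents that add atoms: paraformaldehyde (formaldehyde), C=O; di-tert-butyl dicarbonate, CC(C)(C)OC(=O)OC(=O)OC(C)(C)C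
Why: Second stage of the Corey–Fuchs sequence (Li/Br exchange, rearrangement to the lithium acetylide), hydroxymethylation with formaldehyde and in-situ O-acylation of the alkoxide with Boc2O.

Step 6
Reactants: 11 tert-butyl (4E)-6-methylhept-4-en-2-yn-1-yl carbonate; 6 tert-butyl (2E,4E)-2-{[(tert-butyldimethylsilyl)oxy]methyl}-6-oxohexa-2,4-dienoate
Product: 13 tert-butyl (2E)-2-{[(tert-butyldimethylsilyl)oxy]methyl}-3-[(5S,8S,9S,10S)-10-formyl-2-oxo-8-(propan-2-yl)-1,3-dioxaspiro[4.5]dec-6-en-9-yl]prop-2-enoate, via (4Z)-4-[(2E)-4-methylpent-2-en-1-ylidene]-1,3-dioxolan-2-one 12 (not isolated)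
Conditions: Ph3PAuNTf2 (2 mol %), CH2Cl2, rt; then 6 (0.8 equiv), (5R)-5-benzyl-2,2,3-trimethylimidazolidin-4-one·TFA (20 mol %), MeCN–H2O (95:5), 0 °C → rt
Reagents that add atoms: none
Why: Proposed new method: cationic Au(I) induces 5-exo-dig attack of the Boc carbonyl oxygen anti to gold (isobutene lost) to give the (Z)-alkylidene carbonate 12, a 1-acyloxy diene with the ring oxygen "inside" and the CH2 "outside"; the (E)-iminium ion of 6 with the (5R)-imidazolidinone then undergoes an endo [4+2] at its α,β-bond from the exposed Cα-Re face, with the less hindered, O-activated diene terminus (C–iPr) bonding to Cβ, so that the E-dienophile gives CHO trans to the side chain, endo addition places CHO cis to CH2 and iPr, and all four stereocentres of the cyclohexane half are set together; the closest known reactions are the gold-catalysed rearrangement of propargylic tert-butyl carbonates to 4-alkylidene-1,3-dioxolan-2-ones and the imidazolidinone-catalysed Diels–Alder of 1-acetoxybutadiene with enals (where the (5S) catalyst gives Cα-Si attack).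

Step 7
Reactants: 13 tert-butyl (2E)-2-{[(tert-butyldimethylsilyl)oxy]methyl}-3-[(5S,8S,9S,10S)-10-formyl-2-oxo-8-(propan-2-yl)-1,3-dioxaspiro[4.5]dec-6-en-9-yl]prop-2-enoate
Product: 14 tert-butyl (2E)-2-{[(tert-butyldimethylsilyl)oxy]methyl}-3-[(5S,6S,7S,8R)-6-formyl-2-oxo-8-(propan-2-yl)-1,3-dioxaspiro[4.5]decan-7-yl]prop-2-enoate
Conditions: H2 (3 atm), RhCl(PPh3)3 (10 mol %), benzene–EtOH, rt
Reagents that add atoms: none
Why: Homogeneous hydrogenation with Wilkinson's catalyst reduces the cis-disubstituted ring alkene but not the trisubstituted conjugated enoate, and does not hydrogenolyse the allylic C–O bond; the hindered α-branched aldehyde decarbonylates only on heating, and no stereocentre is created or touched.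

Step 8
Reactants: 14 tert-butyl (2E)-2-{[(tert-butyldimethylsilyl)oxy]methyl}-3-[(5S,6S,7S,8R)-6-formyl-2-oxo-8-(propan-2-yl)-1,3-dioxaspiro[4.5]decan-7-yl]prop-2-enoate
Product: 16 tert-butyl (2E)-2-{[(tert-butyldimethylsilyl)oxy]methyl}-3-[(4S,5R)-3-oxo-5-(propan-2-yl)-1,3,4,5,6,7-hexahydro-2-benzofuran-4-yl]prop-2-enoate, via tert-butyl (2E)-2-{[(tert-butyldimethylsilyl)oxy]methyl}-3-[(4S,5R)-3-hydroxy-5-(propan-2-yl)-1,3,4,5,6,7-hexahydro-2-benzofuran-4-yl]prop-2-enoate 15 (not isolated)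
Conditions: DBU, CH2Cl2, 0 °C → rt; then MnO2, rt
Reagents that add atoms: none
Why: E1cB elimination (allylic strain in the aldehyde enolate turns the C–O bond axial) expels the carbonate, which loses CO2; the freed CH2OH closes onto the new enal as lactol 15, which MnO2 oxidises to the butenolide, while the two remaining stereocentres carry no acidic hydrogen and are retained.

Step 9
Reactants: 16 tert-butyl (2E)-2-{[(tert-butyldimethylsilyl)oxy]methyl}-3-[(4S,5R)-3-oxo-5-(propan-2-yl)-1,3,4,5,6,7-hexahydro-2-benzofuran-4-yl]prop-2-enoate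
Product: 18 (2E)-2-{[(tert-butyldimethylsilyl)oxy]methyl}-3-[(4S,5R)-3-oxo-5-(propan-2-yl)-1,3,4,5,6,7-hexahydro-2-benzofuran-4-yl]prop-2-enoic acid, via the trimethylsilyl ester of this acid 17 (not isolated)
Conditions: TMSOTf, 2,6-lutidine, CH2Cl2, 0 °C; then pH 4 buffer
Reagents that add atoms: none
Why: Silyl-triflate-mediated tert-butyl ester cleavage (loss of isobutene) leaves the primary TBS ether and the butenolide intact; the TMS ester, and any silyloxyfuran formed from the butenolide, revert on aqueous work-up.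

Step 10
Reactants: 14 tert-butyl (2E)-2-{[(tert-butyldimethylsilyl)oxy]methyl}-3-[(5S,6S,7S,8R)-6-formyl-2-oxo-8-(propan-2-yl)-1,3-dioxaspiro[4.5]decan-7-yl]prop-2-enoate
Product: 19 (5S,6S,7S,8R)-7-[(1E)-3-tert-butoxy-2-{[(tert-butyldimethylsilyl)oxy]methyl}-3-oxoprop-1-en-1-yl]-2-oxo-8-(propan-2-yl)-1,3-dioxaspiro[4.5]decane-6-carboxylic acid
Conditions: NaClO2, NaH2PO4, 2-methyl-2-butene, t-BuOH–H2O, 0 °C → rt
Reagents that add atoms: sodium chlorite, [Na+].[O-]Cl=O
Why: Pinnick oxidation converts the hindered aldehyde to the acid at pH 3–4 without epimerisation or β-elimination, with the scavenger protecting the alkene.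

Step 11
Reactants: 19 (5S,6S,7S,8R)-7-[(1E)-3-tert-butoxy-2-{[(tert-butyldimethylsilyl)oxy]methyl}-3-oxoprop-1-en-1-yl]-2-oxo-8-(propan-2-yl)-1,3-dioxaspiro[4.5]decane-6-carboxylic acid
Product: 21 4-methoxybenzyl (1S,2S,5R,6S)-6-[(1E)-3-tert-butoxy-2-{[(tert-butyldimethylsilyl)oxy]methyl}-3-oxoprop-1-en-1-yl]-2-hydroxy-2-(hydroxymethyl)-5-(propan-2-yl)cyclohexane-1-carboxylate, via lithium (1S,2S,5R,6S)-6-[(1E)-3-tert-butoxy-2-{[(tert-butyldimethylsilyl)oxy]methyl}-3-oxoprop-1-en-1-yl]-2-hydroxy-2-(hydroxymethyl)-5-(propan-2-yl)cyclohexane-1-carboxylate 20 (not isolated)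
Conditions: LiOH (3.0 equiv), THF–H2O, 0 °C; evaporate; then PMBCl, Bu4NI (cat.), DMF, rt; used at once in step 12
Reagents that add atoms: 4-methoxybenzyl chloride, COc1ccc(CCl)cc1
Why: Saponification of the five-membered cyclic carbonate (acyl–oxygen cleavage) gives the dihydroxy carboxylate, which cannot lactonise as its salt and is alkylated by SN2 at the carboxylate only; all four stereocentres are retained.

Step 12
Reactants: 18 (2E)-2-{[(tert-butyldimethylsilyl)oxy]methyl}-3-[(4S,5R)-3-oxo-5-(propan-2-yl)-1,3,4,5,6,7-hexahydro-2-benzofuran-4-yl]prop-2-enoic acid; 21 4-methoxybenzyl (1S,2S,5R,6S)-6-[(1E)-3-tert-butoxy-2-{[(tert-butyldimethylsilyl)oxy]methyl}-3-oxoprop-1-en-1-yl]-2-hydroxy-2-(hydroxymethyl)-5-(propan-2-yl)cyclohexane-1-carboxylate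
Product: 22 the fully protected dimer: 21 acylated on its primary hydroxyl by 18 (tertiary OH free; PMB ester, tert-butyl ester and two TBS ethers in place)
Conditions: MNBA, DMAP, Et3N, CH2Cl2, rt
Reagents that add atoms: none
Why: Shiina esterification through the mixed anhydride of 18 acylates only the primary hydroxyl; the tertiary alcohol is inert and no stereocentre is involved.

Step 13
Reactants: 22 the fully protected dimer
Product: 23 CNP0071646.2, (1S,2S,5R,6S)-6-[(1E)-2-carboxy-3-hydroxyprop-1-en-1-yl]-2-hydroxy-2-{[((2E)-2-(hydroxymethyl)-3-[(4S,5R)-3-oxo-5-(propan-2-yl)-1,3,4,5,6,7-hexahydro-2-benzofuran-4-yl]prop-2-enoyl)oxy]methyl}-5-(propan-2-yl)cyclohexane-1-carboxylic acid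
Conditions: TFA–CH2Cl2–H2O (5:5:1), 0 °C → rt; brief aq. NaHCO3 wash, then acidify to pH 3
Reagents that add atoms: none
Why: Acidolysis removes the PMB and tert-butyl esters (alkyl–oxygen cleavage through stabilised cations) and both primary TBS ethers in one operation, leaving the ester link, the butenolide and all stereocentres untouched.

**Compound list**
1 | tert-butyl 2-(diethoxyphosphoryl)acetate | CCOP(=O)(OCC)CC(=O)OC(C)(C)C | starting material
2 | tert-butyl 2-(diethoxyphosphoryl)-3-hydroxypropanoate | CCOP(=O)(OCC)C(CO)C(=O)OC(C)(C)C | intermediate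
3 | tert-butyl 3-[(tert-butyldimethylsilyl)oxy]-2-(diethoxyphosphoryl)propanoate | CCOP(=O)(OCC)C(CO[Si](C)(C)C(C)(C)C)C(=O)OC(C)(C)C | intermediate
4 | (2E)-4,4-dimethoxybut-2-enal (fumaraldehyde mono(dimethyl acetal)) | COC(OC)/C=C/C=O | starting material
5 | tert-butyl (2E,4E)-2-(TBSO-methyl)-6,6-dimethoxyhexa-2,4-dienoate | COC(OC)/C=C/C=C(\CO[Si](C)(C)C(C)(C)C)C(=O)OC(C)(C)C | intermediate (not isolated)
6 | tert-butyl (2E,4E)-2-(TBSO-methyl)-6-oxohexa-2,4-dienoate | O=C/C=C/C=C(\CO[Si](C)(C)C(C)(C)C)C(=O)OC(C)(C)C | intermediate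
7 | (2E)-4-methylpent-2-enal | CC(C)/C=C/C=O | starting material
8 | (3E)-1,1-dibromo-5-methylhexa-1,3-diene | CC(C)/C=C/C=C(Br)Br | intermediate
9 | lithium (3E)-5-methylhex-3-en-1-yn-1-ide | [Li]C#C/C=C/C(C)C | intermediate (not isolated)
10 | lithium (4E)-6-methylhept-4-en-2-yn-1-olate | [Li+].[O-]CC#C/C=C/C(C)C | intermediate (not isolated)
11 | tert-butyl (4E)-6-methylhept-4-en-2-yn-1-yl carbonate | CC(C)/C=C/C#CCOC(=O)OC(C)(C)C | intermediate
12 | (4Z)-4-[(2E)-4-methylpent-2-en-1-ylidene]-1,3-dioxolan-2-one | O=C1OC/C(=C/C=C/C(C)C)O1 | intermediate (not isolated)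
13 | Diels–Alder adduct, (5S,8S,9S,10S)-spiro carbonate cyclohexene aldehyde | CC(C)[C@H]1C=C[C@]2(OC(=O)OC2)[C@@H](C=O)[C@@H]1/C=C(\CO[Si](C)(C)C(C)(C)C)C(=O)OC(C)(C)C | intermediate
14 | (5S,6S,7S,8R)-spiro carbonate cyclohexane aldehyde | CC(C)[C@H]1CC[C@]2(OC(=O)OC2)[C@@H](C=O)[C@@H]1/C=C(\CO[Si](C)(C)C(C)(C)C)C(=O)OC(C)(C)C | intermediate
15 | (4S,5R)-lactol (3-hydroxy-1,3,4,5,6,7-hexahydro-2-benzofuran), mixture at the lactol carbon | CC(C)(C)OC(=O)/C(=C/[C@H]1C2=C(CC[C@@H]1C(C)C)COC2O)CO[Si](C)(C)C(C)(C)C | intermediate (not isolated)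
16 | (4S,5R)-butenolide tert-butyl ester | CC(C)(C)OC(=O)/C(=C/[C@H]1C2=C(CC[C@@H]1C(C)C)COC2=O)CO[Si](C)(C)C(C)(C)C | intermediate
17 | (4S,5R)-butenolide trimethylsilyl ester | C[Si](C)(C)OC(=O)/C(=C/[C@H]1C2=C(CC[C@@H]1C(C)C)COC2=O)CO[Si](C)(C)C(C)(C)C | intermediate (not isolated)
18 | (4S,5R)-butenolide acid | OC(=O)/C(=C/[C@H]1C2=C(CC[C@@H]1C(C)C)COC2=O)CO[Si](C)(C)C(C)(C)C | intermediate
19 | (5S,6S,7S,8R)-spiro carbonate cyclohexane carboxylic acid | CC(C)[C@H]1CC[C@]2(OC(=O)OC2)[C@@H](C(=O)O)[C@@H]1/C=C(\CO[Si](C)(C)C(C)(C)C)C(=O)OC(C)(C)C | intermediate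
20 | lithium (1S,2S,5R,6S)-dihydroxy carboxylate | CC(C)[C@H]1CC[C@@](O)(CO)[C@@H](C(=O)[O-])[C@@H]1/C=C(\CO[Si](C)(C)C(C)(C)C)C(=O)OC(C)(C)C.[Li+] | intermediate (not isolated)
21 | 4-methoxybenzyl (1S,2S,5R,6S)-dihydroxy ester | CC(C)[C@H]1CC[C@@](O)(CO)[C@@H](C(=O)OCc2ccc(OC)cc2)[C@@H]1/C=C(\CO[Si](C)(C)C(C)(C)C)C(=O)OC(C)(C)C | intermediate
22 | fully protected dimer | CC(C)[C@H]1CC[C@@](O)(COC(=O)/C(=C/[C@H]2C3=C(CC[C@@H]2C(C)C)COC3=O)CO[Si](C)(C)C(C)(C)C)[C@@H](C(=O)OCc2ccc(OC)cc2)[C@@H]1/C=C(\CO[Si](C)(C)C(C)(C)C)C(=O)OC(C)(C)C | intermediate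
23 | CNP0071646.2 | CC(C)[C@H]1CC[C@@](O)(COC(=O)/C(=C/[C@H]2C3=C(CC[C@@H]2C(C)C)COC3=O)CO)[C@@H](C(=O)O)[C@@H]1/C=C(\CO)C(=O)O | target

**Totals**
Total steps: 13. Longest linear sequence: 9 steps (1 → 2 → 3 → 6 → 7 → 8 → 9 → 12 → 13; the path through steps 10 and 11 is equally long).

**Three steps most likely to fail**

Step 6. Risks: 6-endo instead of 5-exo gold cyclisation of the conjugated enyne, interference between the two catalysts in one pot, and a slow cycloaddition at the fully substituted diene terminus. The fallback sets out from 8 and comes back at 13. Compound 8 is treated with n-BuLi and paraformaldehyde and quenched with water to give (4E)-6-methylhept-4-en-2-yn-1-ol F1. F1 is cyclised with CO2 (AgOAc, DBU, toluene) through its alkyl carbonate, which gives 12 by 5-exo anti-addition; 12 is isolated this time. The Diels–Alder with 6 is then run as a separate step under the same (5R)-imidazolidinone catalysis, or with a chiral oxazaborolidinium Lewis acid on the purified diene, to reach 13.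

Step 7. Risks: poisoning of the rhodium catalyst by aldehyde decarbonylation, ionisation of the allylic carbonate, or partial reduction of the enoate. The fallback sets out from 13 and comes back at 19 for the cyclohexane half and at 16 for the butenolide half. Pinnick oxidation of 13 gives the unsaturated acid, (5S,8S,9S,10S)-9-[(1E)-3-tert-butoxy-2-(TBSO-methyl)-3-oxoprop-1-en-1-yl]-2-oxo-8-(propan-2-yl)-1,3-dioxaspiro[4.5]dec-6-ene-10-carboxylic acid F2. Metal-free diimide (2-nitrobenzenesulfonyl hydrazide, Et3N) then reduces only its ring alkene to give 19. The butenolide half is taken from 19 instead of 14: LiOH gives 20, and acidification closes the cis-fused hydroxy-lactone, tert-butyl (2E)-2-(TBSO-methyl)-3-[(3aS,4S,5R,7aS)-7a-hydroxy-3-oxo-5-(propan-2-yl)octahydro-2-benzofuran-4-yl]prop-2-enoate F3. F3 is dehydrated by E1cB through its trifluoroacetate ((CF3CO)2O, DMAP, then DBU) to 16.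

Step 11. Risk: the free γ-hydroxy PMB ester 21 relactonises, with loss of PMB alcohol, before or during acylation. The fallback sets out from 14 and comes back only at the target 23; it keeps the ring carbon at the aldehyde oxidation level until after the ester bond is made.
- 14 is converted (MeOTMS, cat. TMSOTf, −78 °C) into its dimethyl acetal, tert-butyl (2E)-2-(TBSO-methyl)-3-[(5S,6S,7S,8R)-6-(dimethoxymethyl)-2-oxo-8-(propan-2-yl)-1,3-dioxaspiro[4.5]decan-7-yl]prop-2-enoate F4.
- K2CO3/MeOH cleaves the carbonate to the diol, tert-butyl (2E)-2-(TBSO-methyl)-3-[(1S,2S,3S,6R)-2-(dimethoxymethyl)-3-hydroxy-3-(hydroxymethyl)-6-(propan-2-yl)cyclohexyl]prop-2-enoate F5, which cannot lactonise.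
- F5 is acylated with 18 (MNBA, DMAP) to the protected dimer acetal F6.
- TFA–H2O removes the acetal, the tert-butyl ester and both TBS groups to give the dimer hydroxy-aldehyde F7.
- Pinnick oxidation of F7 gives 23.

**Further compounds**
F1 | step 6 | (4E)-6-methylhept-4-en-2-yn-1-ol | OCC#C/C=C/C(C)C
F2 | step 7 | (5S,8S,9S,10S)-spiro carbonate cyclohexene carboxylic acid | CC(C)[C@H]1C=C[C@]2(OC(=O)OC2)[C@@H](C(=O)O)[C@@H]1/C=C(\CO[Si](C)(C)C(C)(C)C)C(=O)OC(C)(C)C
F3 | step 7 | (3aS,4S,5R,7aS)-cis-fused 7a-hydroxy lactone | CC(C)[C@H]1CC[C@@]2(O)COC(=O)[C@H]2[C@@H]1/C=C(\CO[Si](C)(C)C(C)(C)C)C(=O)OC(C)(C)C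
F4 | step 11 | dimethyl acetal of 14 | CC(C)[C@H]1CC[C@]2(OC(=O)OC2)[C@@H](C(OC)OC)[C@@H]1/C=C(\CO[Si](C)(C)C(C)(C)C)C(=O)OC(C)(C)C
F5 | step 11 | diol dimethyl acetal | CC(C)[C@H]1CC[C@@](O)(CO)[C@@H](C(OC)OC)[C@@H]1/C=C(\CO[Si](C)(C)C(C)(C)C)C(=O)OC(C)(C)C
F6 | step 11 | protected dimer dimethyl acetal | CC(C)[C@H]1CC[C@@](O)(COC(=O)/C(=C/[C@H]2C3=C(CC[C@@H]2C(C)C)COC3=O)CO[Si](C)(C)C(C)(C)C)[C@@H](C(OC)OC)[C@@H]1/C=C(\CO[Si](C)(C)C(C)(C)C)C(=O)OC(C)(C)C
F7 | step 11 | dimer hydroxy-aldehyde (ring CHO in place of ring CO2H of 23) | CC(C)[C@H]1CC[C@@](O)(COC(=O)/C(=C/[C@H]2C3=C(CC[C@@H]2C(C)C)COC3=O)CO)[C@@H](C=O)[C@@H]1/C=C(\CO)C(=O)O
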